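**Plan**
Numbering (cembrane): C1 = ring CH carrying C15; C15 carries methyl C17 and carbonyl C16; C2 = lactone CH2; C3 = lactone O–CH; C4 = C(OH)CH3; C7 = CH–OOH; C8 = C(=C19H2); C11/C12 = epoxide carbons.
Cuts, in retrosynthetic order: C7–OO with C19–H (ene reaction of the C7=C8 olefin), C16–O3 (lactonisation), C2–C3 (ring-closing intramolecular vinylogous aldol), C1–CH3 and C13–C14 (enol tosylate methylation, acetoacetate dianion alkylation), C5–C6 (sulfone–epoxide coupling).
Forward: the C3–C13 chain is built from geranyl bromide and (R)-2-methylglycidol, the 11,12-epoxide is set on the open chain, the C14–C17 ester end is added, the 14-membered carbocycle is closed at C2–C3, the δ-lactone is closed next, C1=C15 is reduced, and the hydroperoxide comes last.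
Stereochemistry: C4 from (R)-2-methylglycidol; C11/C12 by Sharpless epoxidation; C3 by Felkin–Anh addition under control of C4; C1 by hydrogen delivery anti to the ring bridge; C15 by equilibration; C7 by the face of the ene reaction.
Enabling feature: in the lactone ring O–C3–C2–C1–C15–C16 the CH2 carbon C2 is γ to the C16 carbonyl, and C3 is an oxygen-bearing carbon whose neighbour C4 carries no hydrogen. The C2–C3 bond, shared by the lactone and the 14-membered ring, is therefore the bond of a vinylogous aldol addition of an ester dienolate to a non-enolisable aldehyde.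

Key step: step 13

Remark: 1, 3 and 10 are taken as commercial; 18 is drawn with the olefin geometry expected from retention, and either geometry converges in step 14.

Step 1
Reactants: 1 geranyl bromide
Product: 2 geranyl phenyl sulfone
Conditions: PhSO2Na, DMF, 23 °C
Reagents that add atoms: sodium benzenesulfinate, [Na+].[O-]S(=O)c1ccccc1
Why: S-alkylation of the sulfinate at the primary allylic bromide (SN2 substitution) should give the sulfone without allylic transposition and makes C6 a stabilised carbanion site.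

Step 2
Reactants: 3 (R)-2-methylglycidol
Product: 4 (S)-2-{[(4-methoxybenzyl)oxy]methyl}-2-methyloxirane
Conditions: NaH, 4-methoxybenzyl chloride, Bu4NI (cat.), THF/DMF, 0 → 23 °C
Reagents that add atoms: 4-methoxybenzyl chloride, COc1ccc(CCl)cc1
Why: Williamson etherification of the primary alkoxide leaves the C4 stereocentre untouched (the descriptor changes from R to S only through the priority rules).

Step 3
Reactants: 2 geranyl phenyl sulfone; 4 (S)-2-{[(4-methoxybenzyl)oxy]methyl}-2-methyloxirane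
Product: 5 (2S,5E)-1-[(4-methoxybenzyl)oxy]-2,6,10-trimethyl-4-(phenylsulfonyl)undeca-5,9-dien-2-ol (C4 epimers)
Conditions: n-BuLi, THF, −78 °C; then 4, DMPU, −78 → 23 °C
Reagents that add atoms: none
Why: The α-sulfonyl allyl anion reacts at its α-carbon and opens the 2,2-disubstituted epoxide at the unsubstituted CH2 (sulfone carbanion alkylation), which forms C5–C6 and frees the C4 tertiary alcohol with its configuration retained.

Step 4
Reactants: 5 (2S,5E)-1-[(4-methoxybenzyl)oxy]-2,6,10-trimethyl-4-(phenylsulfonyl)undeca-5,9-dien-2-ol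
Product: 6 (2S,5E)-1-[(4-methoxybenzyl)oxy]-2,6,10-trimethylundeca-5,9-dien-2-ol
Conditions: PdCl2(dppp) (5 mol %), LiBHEt3, THF, 0 °C
Reagents that add atoms: none
Why: Palladium-catalysed reductive desulfonylation of the allylic sulfone through a π-allyl intermediate should deliver hydride to the less substituted allyl terminus C6 and keep the E-trisubstituted C7=C8 olefin.

Step 5
Reactants: 6 (2S,5E)-1-[(4-methoxybenzyl)oxy]-2,6,10-trimethylundeca-5,9-dien-2-ol
Product: 7 triethyl{[(2S,5E)-1-[(4-methoxybenzyl)oxy]-2,6,10-trimethylundeca-5,9-dien-2-yl]oxy}silane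
Conditions: Et3SiOTf, 2,6-lutidine, CH2Cl2, −78 → 0 °C
Reagents that add atoms: triethylsilyl trifluoromethanesulfonate, CC[Si](CC)(CC)OS(=O)(=O)C(F)(F)F
Why: Silylation of the hindered tertiary alcohol with the silyl triflate puts a non-chelating group on O4, as needed for Felkin–Anh control in step 13.

Step 6
Reactants: 7 triethyl{[(2S,5E)-1-[(4-methoxybenzyl)oxy]-2,6,10-trimethylundeca-5,9-dien-2-yl]oxy}silane
Product: 8 (2E,6E,10S)-11-[(4-methoxybenzyl)oxy]-2,6,10-trimethyl-10-[(triethylsilyl)oxy]undeca-2,6-dien-1-ol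
Conditions: SeO2 (cat.), t-BuOOH, salicylic acid (cat.), CH2Cl2, 23 °C
Reagents that add atoms: tert-butyl hydroperoxide, CC(C)(C)OO
Why: Selenium dioxide allylic oxidation (ene reaction then 2,3-sigmatropic shift) is selective for the E-methyl group of the terminal gem-dimethyl olefin and gives the E allylic alcohol at C13.

Step 7
Reactants: 8 (2E,6E,10S)-11-[(4-methoxybenzyl)oxy]-2,6,10-trimethyl-10-[(triethylsilyl)oxy]undeca-2,6-dien-1-ol
Product: 9 {(2S,3S)-3-[(3E,7S)-8-[(4-methoxybenzyl)oxy]-3,7-dimethyl-7-[(triethylsilyl)oxy]oct-3-en-1-yl]-2-methyloxiran-2-yl}methanol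
Conditions: Ti(OiPr)4, L-(+)-diethyl tartrate, t-BuOOH, 4 Å molecular sieves, CH2Cl2, −20 °C
Reagents that add atoms: tert-butyl hydroperoxide, CC(C)(C)OO
Why: Sharpless asymmetric epoxidation acts only on the allylic alcohol olefin, and the L-(+)-tartrate ligand sets C11 and C12 as S,S by reagent control while the isolated C7=C8 olefin is left alone.

Step 8
Reactants: 9 {(2S,3S)-3-[(3E,7S)-8-[(4-methoxybenzyl)oxy]-3,7-dimethyl-7-[(triethylsilyl)oxy]oct-3-en-1-yl]-2-methyloxiran-2-yl}methanol; 10 methyl 2-methylacetoacetate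
Product: 13 methyl 5-{(2S,3S)-3-[(3E,7S)-8-[(4-methoxybenzyl)oxy]-3,7-dimethyl-7-[(triethylsilyl)oxy]oct-3-en-1-yl]-2-methyloxiran-2-yl}-2-methyl-3-oxopentanoate (C2 epimers), via acetoacetate dianion 11 (not isolated), via epoxy triflate 12 (not isolated)
Conditions: 10, NaH then n-BuLi, THF, 0 °C; 9, Tf2O, 2,6-lutidine, CH2Cl2, −78 °C; combined, THF, −78 → −40 °C
Reagents that add atoms: none
Why: The terminal carbon of the acetoacetate dianion alkylates the primary triflate at low temperature (dianion γ-alkylation), which should form C13–C14 faster than the enolate can open the trisubstituted epoxide.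

Step 9
Reactants: 13 methyl 5-{(2S,3S)-3-[(3E,7S)-8-[(4-methoxybenzyl)oxy]-3,7-dimethyl-7-[(triethylsilyl)oxy]oct-3-en-1-yl]-2-methyloxiran-2-yl}-2-methyl-3-oxopentanoate
Product: 14 methyl (2E)-5-{(2S,3S)-3-[(3E,7S)-8-[(4-methoxybenzyl)oxy]-3,7-dimethyl-7-[(triethylsilyl)oxy]oct-3-en-1-yl]-2-methyloxiran-2-yl}-2-methyl-3-[(4-methylbenzenesulfonyl)oxy]pent-2-enoate
Conditions: TsCl, N-methylimidazole, Et3N, CH2Cl2, −15 → 0 °C
Reagents that add atoms: 4-toluenesulfonyl chloride, Cc1ccc(cc1)S(Cl)(=O)=O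
Why: O-sulfonylation of the non-chelated amine enolate of the α-substituted β-keto ester (stereoselective enol tosylation) should give the E enol tosylate, with the tosyloxy group trans to the ester.

Step 10
Reactants: 14 methyl (2E)-5-{(2S,3S)-3-[(3E,7S)-8-[(4-methoxybenzyl)oxy]-3,7-dimethyl-7-[(triethylsilyl)oxy]oct-3-en-1-yl]-2-methyloxiran-2-yl}-2-methyl-3-[(4-methylbenzenesulfonyl)oxy]pent-2-enoate
Product: 15 methyl (2Z)-5-{(2S,3S)-3-[(3E,7S)-8-[(4-methoxybenzyl)oxy]-3,7-dimethyl-7-[(triethylsilyl)oxy]oct-3-en-1-yl]-2-methyloxiran-2-yl}-2,3-dimethylpent-2-enoate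
Conditions: MeZnCl, PdCl2(dppf) (5 mol %), THF, 23 °C
Reagents that add atoms: methylzinc chloride, C[Zn]Cl
Why: Negishi cross-coupling of the enol tosylate proceeds with retention of olefin geometry, so the new methyl group (C2) ends trans to the ester and the C14 chain cis to it.

Step 11
Reactants: 15 methyl (2Z)-5-{(2S,3S)-3-[(3E,7S)-8-[(4-methoxybenzyl)oxy]-3,7-dimethyl-7-[(triethylsilyl)oxy]oct-3-en-1-yl]-2-methyloxiran-2-yl}-2,3-dimethylpent-2-enoate
Product: 16 methyl (2Z)-5-{(2S,3S)-3-[(3E,7S)-8-hydroxy-3,7-dimethyl-7-[(triethylsilyl)oxy]oct-3-en-1-yl]-2-methyloxiran-2-yl}-2,3-dimethylpent-2-enoate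
Conditions: DDQ, CH2Cl2/pH 7 buffer, 0 °C
Reagents that add atoms: none
Why: Oxidative cleavage of the 4-methoxybenzyl ether by hydride abstraction frees the C3 alcohol without touching the epoxide, the silyl ether or the olefins.

Step 12
Reactants: 16 methyl (2Z)-5-{(2S,3S)-3-[(3E,7S)-8-hydroxy-3,7-dimethyl-7-[(triethylsilyl)oxy]oct-3-en-1-yl]-2-methyloxiran-2-yl}-2,3-dimethylpent-2-enoate
Product: 17 methyl (2Z)-5-{(2S,3S)-3-[(3E,7S)-3,7-dimethyl-8-oxo-7-[(triethylsilyl)oxy]oct-3-en-1-yl]-2-methyloxiran-2-yl}-2,3-dimethylpent-2-enoate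
Conditions: Dess–Martin periodinane, NaHCO3, CH2Cl2, 0 → 23 °C
Reagents that add atoms: none
Why: Dess–Martin oxidation gives the aldehyde, which cannot enolise or epimerise because C4 carries no hydrogen.

Step 13
Reactants: 17 methyl (2Z)-5-{(2S,3S)-3-[(3E,7S)-3,7-dimethyl-8-oxo-7-[(triethylsilyl)oxy]oct-3-en-1-yl]-2-methyloxiran-2-yl}-2,3-dimethylpent-2-enoate
Product: 18 methyl (1(15)E,3R,4S,7E,11S,12S)-11,12-epoxy-3-hydroxy-4-[(triethylsilyl)oxy]cembra-1(15),7-dien-16-oate
Conditions: Al(OC6H3-2,6-Ph2)3 (2.2 equiv), toluene, −78 °C; then lithium 2,2,6,6-tetramethylpiperidide (2.2 equiv), THF, −78 °C, 5 mM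
Reagents that add atoms: none
Why: The aluminium tris(2,6-diphenylphenoxide) binds the aldehyde and the ester carbonyl oxygens and wraps both in its aryl pocket, so the hindered lithium amide cannot add to the aldehyde and removes the one exposed acidic proton, on the C2 methyl group trans to the ester; the aluminium-bound dienolate, whose α-carbon C15 is buried, then attacks the activated aldehyde through its γ-carbon C2. The closest known reaction type is the intramolecular vinylogous aldol reaction of ω-formyl α,β-unsaturated esters with this reagent pair, which closes 10- to 16-membered macrolide rings. The new C2–C3 bond closes the 14-membered carbocycle in a 14-exo-trig addition to the aldehyde and leaves the C3 oxygen δ to C16, ready for the lactone closure of step 14. The new stereocentre C3 is controlled by C4 through a polar Felkin–Anh transition state: the C4–OSiEt3 bond stands anti to the incoming C2, which passes the C4 methyl group and not the C5 methylene, and this gives 3R; the monodentate, bulky aluminium centre rules out a chelate. The step needs γ- over α-attack (secured by the shielded, fully substituted C15), deprotonation of the C2 methyl and not of C14 (secured by the 2Z geometry, which puts C14 next to the complexed carbonyl), ring closure over oligomerisation (5 mM) and an intact 11,12-epoxide (the two equivalents of Lewis acid are taken up by the two carbonyl groups at −78 °C).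

Step 14
Reactants: 18 methyl (1(15)E,3R,4S,7E,11S,12S)-11,12-epoxy-3-hydroxy-4-[(triethylsilyl)oxy]cembra-1(15),7-dien-16-oate
Product: 20 (3R,4S,7E,11S,12S)-11,12-epoxy-4-[(triethylsilyl)oxy]cembra-1(15),7-dien-16,3-olide, via Z-enoate isomer 19 (not isolated)
Conditions: hν (254 nm), MeCN, 0 °C; then DBU (cat.), 23 → 50 °C
Reagents that add atoms: none
Why: Photochemical E/Z isomerisation of the conjugated ester brings C16 next to C2, and the C3 hydroxyl then closes the six-membered lactone by base-catalysed transesterification (isomerisation–lactonisation), any deconjugated photoproduct being drawn into the same conjugated lactone by DBU.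

Step 15
Reactants: 20 (3R,4S,7E,11S,12S)-11,12-epoxy-4-[(triethylsilyl)oxy]cembra-1(15),7-dien-16,3-olide
Product: 22 (1R,3R,4S,7E,11S,12S,15S)-11,12-epoxy-4-[(triethylsilyl)oxy]cembr-7-en-16,3-olide, via 15-epi lactone 21 (not isolated)
Conditions: NiCl2·6H2O, NaBH4, MeOH/THF, 0 °C; then DBU, toluene, 60 °C
Reagents that add atoms: none
Why: Conjugate reduction by nickel boride adds two hydrogens to the lactone face opposite the C3–C4 bond and the ring bridge, which sets C1 as R, and base equilibration of the enolisable C15 then moves its methyl group to the equatorial position trans to C14 (15S).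

Step 16
Reactants: 22 (1R,3R,4S,7E,11S,12S,15S)-11,12-epoxy-4-[(triethylsilyl)oxy]cembr-7-en-16,3-olide
Product: 23 (1R,3R,4S,7E,11S,12S,15S)-11,12-epoxy-4-hydroxycembr-7-en-16,3-olide
Conditions: Bu4NF, AcOH, THF, 0 → 23 °C
Reagents that add atoms: none
Why: Buffered fluoride desilylation frees the C4 tertiary alcohol without opening the lactone or the epoxide.

Step 17
Reactants: 23 (1R,3R,4S,7E,11S,12S,15S)-11,12-epoxy-4-hydroxycembr-7-en-16,3-olide
Product: 24 (1R,3R,4S,7S,11S,12S,15S)-11,12-epoxy-7-hydroperoxy-4-hydroxycembr-8(19)-en-16,3-olide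
Conditions: O2, tetraphenylporphyrin (cat.), hν (visible), CH2Cl2, −20 °C
Reagents that add atoms: oxygen, O=O
Why: The Schenck ene reaction of singlet oxygen with the only olefin forms the C7–O bond and removes a C19 hydrogen on the more crowded side of the double bond (cis effect); C7 is set by suprafacial attack on the exposed outer face of the ring olefin, and this is the least secure stereocentre of the route.

**Compound list**
1 | geranyl bromide, (2E)-1-bromo-3,7-dimethylocta-2,6-diene | BrC/C=C(\C)CCC=C(C)C | starting material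
2 | geranyl phenyl sulfone | O=S(=O)(C/C=C(\C)CCC=C(C)C)c1ccccc1 | intermediate
3 | (R)-2-methylglycidol | OC[C@@]1(C)OC1 | starting material
4 | (S)-2-{[(4-methoxybenzyl)oxy]methyl}-2-methyloxirane | COc1ccc(COC[C@@]2(C)OC2)cc1 | intermediate
5 | (2S,5E)-1-[(4-methoxybenzyl)oxy]-2,6,10-trimethyl-4-(phenylsulfonyl)undeca-5,9-dien-2-ol (C4 epimers) | COc1ccc(COC[C@@](C)(O)CC(/C=C(\C)CCC=C(C)C)S(=O)(=O)c2ccccc2)cc1 | intermediate
6 | (2S,5E)-1-[(4-methoxybenzyl)oxy]-2,6,10-trimethylundeca-5,9-dien-2-ol | COc1ccc(COC[C@@](C)(O)CC/C=C(\C)CCC=C(C)C)cc1 | intermediate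
7 | triethyl{[(2S,5E)-1-[(4-methoxybenzyl)oxy]-2,6,10-trimethylundeca-5,9-dien-2-yl]oxy}silane | COc1ccc(COC[C@@](C)(O[Si](CC)(CC)CC)CC/C=C(\C)CCC=C(C)C)cc1 | intermediate
8 | (2E,6E,10S)-11-[(4-methoxybenzyl)oxy]-2,6,10-trimethyl-10-[(triethylsilyl)oxy]undeca-2,6-dien-1-ol | COc1ccc(COC[C@@](C)(O[Si](CC)(CC)CC)CC/C=C(\C)CC/C=C(\C)CO)cc1 | intermediate
9 | {(2S,3S)-3-[(3E,7S)-8-[(4-methoxybenzyl)oxy]-3,7-dimethyl-7-[(triethylsilyl)oxy]oct-3-en-1-yl]-2-methyloxiran-2-yl}methanol | COc1ccc(COC[C@@](C)(O[Si](CC)(CC)CC)CC/C=C(\C)CC[C@@H]2O[C@@]2(C)CO)cc1 | intermediate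
10 | methyl 2-methylacetoacetate | COC(=O)C(C)C(C)=O | starting material
11 | sodium lithium dianion of methyl 2-methylacetoacetate | [Li+].[Na+].C=C([O-])C(C)=C([O-])OC | intermediate
12 | trifluoromethanesulfonate of 9 (epoxy triflate) | COc1ccc(COC[C@@](C)(O[Si](CC)(CC)CC)CC/C=C(\C)CC[C@@H]2O[C@@]2(C)COS(=O)(=O)C(F)(F)F)cc1 | intermediate
13 | methyl 5-{(2S,3S)-3-[(3E,7S)-8-[(4-methoxybenzyl)oxy]-3,7-dimethyl-7-[(triethylsilyl)oxy]oct-3-en-1-yl]-2-methyloxiran-2-yl}-2-methyl-3-oxopentanoate (C2 epimers) | COc1ccc(COC[C@@](C)(O[Si](CC)(CC)CC)CC/C=C(\C)CC[C@@H]2O[C@@]2(C)CCC(=O)C(C)C(=O)OC)cc1 | intermediate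
14 | methyl (2E)-5-{(2S,3S)-3-[(3E,7S)-8-[(4-methoxybenzyl)oxy]-3,7-dimethyl-7-[(triethylsilyl)oxy]oct-3-en-1-yl]-2-methyloxiran-2-yl}-2-methyl-3-[(4-methylbenzenesulfonyl)oxy]pent-2-enoate | COc1ccc(COC[C@@](C)(O[Si](CC)(CC)CC)CC/C=C(\C)CC[C@@H]2O[C@@]2(C)CC/C(OS(=O)(=O)c3ccc(C)cc3)=C(/C)C(=O)OC)cc1 | intermediate
15 | methyl (2Z)-5-{(2S,3S)-3-[(3E,7S)-8-[(4-methoxybenzyl)oxy]-3,7-dimethyl-7-[(triethylsilyl)oxy]oct-3-en-1-yl]-2-methyloxiran-2-yl}-2,3-dimethylpent-2-enoate | COc1ccc(COC[C@@](C)(O[Si](CC)(CC)CC)CC/C=C(\C)CC[C@@H]2O[C@@]2(C)CC/C(C)=C(/C)C(=O)OC)cc1 | intermediate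
16 | methyl (2Z)-5-{(2S,3S)-3-[(3E,7S)-8-hydroxy-3,7-dimethyl-7-[(triethylsilyl)oxy]oct-3-en-1-yl]-2-methyloxiran-2-yl}-2,3-dimethylpent-2-enoate | OC[C@@](C)(O[Si](CC)(CC)CC)CC/C=C(\C)CC[C@@H]1O[C@@]1(C)CC/C(C)=C(/C)C(=O)OC | intermediate
17 | methyl (2Z)-5-{(2S,3S)-3-[(3E,7S)-3,7-dimethyl-8-oxo-7-[(triethylsilyl)oxy]oct-3-en-1-yl]-2-methyloxiran-2-yl}-2,3-dimethylpent-2-enoate | O=C[C@@](C)(O[Si](CC)(CC)CC)CC/C=C(\C)CC[C@@H]1O[C@@]1(C)CC/C(C)=C(/C)C(=O)OC | intermediate
18 | methyl (1(15)E,3R,4S,7E,11S,12S)-11,12-epoxy-3-hydroxy-4-[(triethylsilyl)oxy]cembra-1(15),7-dien-16-oate (14-membered carbocycle, exocyclic C1=C15 with C2 trans to CO2Me) | C1C[C@@H]2O[C@@]2(C)CC/C(=C(/C)C(=O)OC)C[C@@H](O)[C@@](C)(O[Si](CC)(CC)CC)CC/C=C1\C | intermediate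
19 | 1(15)Z isomer of 18 | C1C[C@@H]2O[C@@]2(C)CC/C(=C(\C)C(=O)OC)C[C@@H](O)[C@@](C)(O[Si](CC)(CC)CC)CC/C=C1\C | intermediate
20 | (3R,4S,7E,11S,12S)-11,12-epoxy-4-[(triethylsilyl)oxy]cembra-1(15),7-dien-16,3-olide (bridged α,β-unsaturated δ-lactone) | C1C[C@@H]2O[C@@]2(C)CCC3=C(C)C(=O)O[C@H](C3)[C@@](C)(O[Si](CC)(CC)CC)CC/C=C1\C | intermediate
21 | (1R,3R,4S,7E,11S,12S,15R)-11,12-epoxy-4-[(triethylsilyl)oxy]cembr-7-en-16,3-olide (15-epimer of 22) | C1C[C@@H]2O[C@@]2(C)CC[C@@H]3C[C@@H](OC(=O)[C@@H]3C)[C@@](C)(O[Si](CC)(CC)CC)CC/C=C1\C | intermediate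
22 | (1R,3R,4S,7E,11S,12S,15S)-11,12-epoxy-4-[(triethylsilyl)oxy]cembr-7-en-16,3-olide | C1C[C@@H]2O[C@@]2(C)CC[C@@H]3C[C@@H](OC(=O)[C@H]3C)[C@@](C)(O[Si](CC)(CC)CC)CC/C=C1\C | intermediate
23 | (1R,3R,4S,7E,11S,12S,15S)-11,12-epoxy-4-hydroxycembr-7-en-16,3-olide | C1C[C@@H]2O[C@@]2(C)CC[C@@H]3C[C@@H](OC(=O)[C@H]3C)[C@@](C)(O)CC/C=C1\C | intermediate
24 | (1R,3R,4S,7S,11S,12S,15S)-11,12-epoxy-7-hydroperoxy-4-hydroxycembr-8(19)-en-16,3-olide | C=C1CC[C@@H]2O[C@@]2(C)CC[C@@H]2C[C@@H](OC(=O)[C@H]2C)[C@@](C)(O)CC[C@@H]1OO | target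

**Step count and risks**
Total steps: 17. Longest linear sequence: 16 steps (from 1 through steps 1 and 3–17).

Steps most likely to fail:

Step 13. The addition may take place on both faces of the aldehyde, because the C4 methyl and the C5 methylene differ little in size, so that 18 would form as a mixture of C3 epimers. The fallback sets out from 18 (as the epimer mixture) and sets C3 by reduction instead of by C–C bond formation. Dess–Martin oxidation of the C3 carbinol should give the macrocyclic C3 ketone F1. Bu4NF/AcOH then removes the silyl group to give the α-hydroxy ketone F2. Zn(BH4)2 in Et2O at −78 °C reduces the zinc chelate of the C3 carbonyl and the C4 hydroxyl from the face of the C4 methyl group and should give the 3R,4S diol ester F3. Irradiation and DBU as in step 14 lead, via the Z enoate F4, to the unsaturated hydroxy lactone F5. Nickel boride and then DBU as in step 15 lead, via the 15-epimer F6, to 23, where the route is rejoined.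

Step 17. Singlet oxygen may attack both faces of the C7=C8 olefin, and hydrogen abstraction from C6 may compete with abstraction from C19. The fallback sets out from 23 and fixes C7 by reagent control. Photo-oxygenation as in step 17 gives the C7-epimeric hydroperoxides F9, which are reduced in the same flask with PPh3 to the C7-epimeric allylic alcohols F10. MnO2 oxidises both epimers to the single enone F11. Corey–Bakshi–Shibata reduction with (S)-2-methyl-CBS-oxazaborolidine and BH3·SMe2 should give the 7R allylic alcohol F12. MsCl/Et3N gives the mesylate F13, and displacement with anhydrous H2O2 in Et2O (SN2, inversion) comes back to 24.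

Step 14. The photochemical isomerisation may stop at a photostationary mixture, or lactonisation of the hindered Z ester may be slower than photodecomposition. The fallback sets out from 18 and reaches the lactone through the deconjugated ester. LiN(iPr)2 (3 equiv) in THF/HMPA at −78 °C removes a proton from C14, the γ-carbon cis to the ester; kinetic α-protonation with AcOH at −78 °C should give the β,γ-unsaturated hydroxy ester F7, in which rotation about C1–C15 is free. DBU in toluene at 80 °C then closes the β,γ-unsaturated lactone F8 and moves its double bond into conjugation, which comes back to 20.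

Further compounds
F1 | step 13 | methyl (1(15)E,4S,7E,11S,12S)-11,12-epoxy-3-oxo-4-[(triethylsilyl)oxy]cembra-1(15),7-dien-16-oate | C1C[C@@H]2O[C@@]2(C)CC/C(=C(/C)C(=O)OC)CC(=O)[C@@](C)(O[Si](CC)(CC)CC)CC/C=C1\C
F2 | step 13 | methyl (1(15)E,4S,7E,11S,12S)-11,12-epoxy-4-hydroxy-3-oxocembra-1(15),7-dien-16-oate | C1C[C@@H]2O[C@@]2(C)CC/C(=C(/C)C(=O)OC)CC(=O)[C@@](C)(O)CC/C=C1\C
F3 | step 13 | methyl (1(15)E,3R,4S,7E,11S,12S)-11,12-epoxy-3,4-dihydroxycembra-1(15),7-dien-16-oate | C1C[C@@H]2O[C@@]2(C)CC/C(=C(/C)C(=O)OC)C[C@@H](O)[C@@](C)(O)CC/C=C1\C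
F4 | step 13 | 1(15)Z isomer of F3 | C1C[C@@H]2O[C@@]2(C)CC/C(=C(\C)C(=O)OC)C[C@@H](O)[C@@](C)(O)CC/C=C1\C
F5 | step 13 | (3R,4S,7E,11S,12S)-11,12-epoxy-4-hydroxycembra-1(15),7-dien-16,3-olide | C1C[C@@H]2O[C@@]2(C)CCC3=C(C)C(=O)O[C@H](C3)[C@@](C)(O)CC/C=C1\C
F6 | step 13 | (1R,3R,4S,7E,11S,12S,15R)-11,12-epoxy-4-hydroxycembr-7-en-16,3-olide (15-epimer of 23) | C1C[C@@H]2O[C@@]2(C)CC[C@@H]3C[C@@H](OC(=O)[C@@H]3C)[C@@](C)(O)CC/C=C1\C
F7 | step 14 | methyl (3R,4S,7E,11S,12S)-11,12-epoxy-3-hydroxy-4-[(triethylsilyl)oxy]cembra-1(14),7-dien-16-oate (C15 epimers) | C1C[C@@H]2O[C@@]2(C)CC=C(C(C)C(=O)OC)C[C@@H](O)[C@@](C)(O[Si](CC)(CC)CC)CC/C=C1\C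
F8 | step 14 | (3R,4S,7E,11S,12S)-11,12-epoxy-4-[(triethylsilyl)oxy]cembra-1(14),7-dien-16,3-olide (C15 epimers) | C1C[C@@H]2O[C@@]2(C)CC=C3C[C@@H](OC(=O)C3C)[C@@](C)(O[Si](CC)(CC)CC)CC/C=C1\C
F9 | step 17 | (1R,3R,4S,11S,12S,15S)-11,12-epoxy-7-hydroperoxy-4-hydroxycembr-8(19)-en-16,3-olide (C7 epimers) | C=C1CC[C@@H]2O[C@@]2(C)CC[C@@H]2C[C@@H](OC(=O)[C@H]2C)[C@@](C)(O)CCC1OO
F10 | step 17 | (1R,3R,4S,11S,12S,15S)-11,12-epoxy-4,7-dihydroxycembr-8(19)-en-16,3-olide (C7 epimers) | C=C1CC[C@@H]2O[C@@]2(C)CC[C@@H]2C[C@@H](OC(=O)[C@H]2C)[C@@](C)(O)CCC1O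
F11 | step 17 | (1R,3R,4S,11S,12S,15S)-11,12-epoxy-4-hydroxy-7-oxocembr-8(19)-en-16,3-olide | C=C1CC[C@@H]2O[C@@]2(C)CC[C@@H]2C[C@@H](OC(=O)[C@H]2C)[C@@](C)(O)CCC1=O
F12 | step 17 | (1R,3R,4S,7R,11S,12S,15S)-11,12-epoxy-4,7-dihydroxycembr-8(19)-en-16,3-olide | C=C1CC[C@@H]2O[C@@]2(C)CC[C@@H]2C[C@@H](OC(=O)[C@H]2C)[C@@](C)(O)CC[C@H]1O
F13 | step 17 | 7-methanesulfonate of F12 | C=C1CC[C@@H]2O[C@@]2(C)CC[C@@H]2C[C@@H](OC(=O)[C@H]2C)[C@@](C)(O)CC[C@H]1OS(C)(=O)=O
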